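**Plan**

- Retrosynthesis: the lactone is opened to a 2-methylene-1,4-diol (C16-OH, C2-OH), the C19 acetate is taken back to a methyl ester, and the 14-membered ring is cut at C7=C8.
- The ring itself allows this cut: C19 on C8 lies cis to C6 across C7=C8 (C6 and C9 trans), the geometry of a Z-α-alkyl enoate, so C19 as an ester acidifies C8 for a phosphonate that meets a C7 aldehyde.
- Further cuts: C8–C9 (phosphonoacetate alkylation), C15–C16 and C15=C17 (Weinreb amide to alkoxymethyl ketone to methylene), C1–C2 (aldol), C10–C11 and C2–C3 (alkenylalane plus ethylene oxide or formaldehyde).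
- Forward: two alkynols are methylaluminated to the C9–C15 acid and the C2–C7 enal; these are joined at C1–C2 and extended at C15 and C9; the carbocycle is closed at C7=C8; the five-membered lactone is formed last.
- Stereochemistry: C1 and C2 come from the Evans syn-aldol with (R)-4-benzyl-2-oxazolidinone (syn adduct = cis ring fusion); E-C3=C4 and E-C11=C12 come from syn-carboalumination; C19 cis to C6 comes from the trifluoroethyl phosphonate.

Key step: step 19

Remark on numbering: cembrane numbering is used throughout (C1 ring-fusion CH bearing C15; C2 the O–CH; ring alkenes C3=C4, C7=C8, C11=C12; C19 on C8; C15/C16/C17 the lactone α-carbon, carbonyl carbon and exocyclic CH2). The CIP label at C1 is R while C15 is a carbonyl carbon (18–25) and S from 26 onward, without any change in space.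

Remark on C8: the phosphonates 29–31 are formed as mixtures of C8 epimers, which is without consequence because C8 becomes sp2 in step 19.

Remark on protecting groups: the C16 oxygen is carried as a PMB ether and the C2 oxygen as a TBS ether; the C9 terminus is carried as a chloride and the C7 terminus as a primary TBS ether.

**Route**

Step 1
Reactants: 1 hex-5-yn-1-ol
Product: 2 tert-butyl(hex-5-yn-1-yloxy)dimethylsilane
Conditions: TBSCl, imidazole, DMF, rt
Reagents that add atoms: tert-butyldimethylsilyl chloride, CC(C)(C)[Si](C)(C)Cl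
Why: Imidazole-mediated silylation of a primary alcohol should proceed cleanly, the terminal alkyne being inert.

Step 2
Reactants: 2 tert-butyl(hex-5-yn-1-yloxy)dimethylsilane
Product: 5 (E)-8-[(tert-butyldimethylsilyl)oxy]-4-methyloct-3-en-1-ol, via alkenylalane 3 (not isolated), via lithium alanate 4 (not isolated)
Conditions: Me3Al, Cp2ZrCl2 (0.25 equiv), CH2Cl2, rt; volatiles removed; n-BuLi, THF, −78 → 0 °C; ethylene oxide, 0 °C → rt
Reagents that add atoms: trimethylaluminium, C[Al](C)C; ethylene oxide, C1CO1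
Why: Negishi zirconium-catalysed methylalumination adds methyl and aluminium syn across the alkyne with aluminium at the terminus, and the alanate opens ethylene oxide with retention, so E-C11=C12 and the C9–C10 unit should arise in one flask.

Step 3
Reactants: 5 (E)-8-[(tert-butyldimethylsilyl)oxy]-4-methyloct-3-en-1-ol
Product: 6 tert-butyl{[(E)-8-chloro-5-methyloct-5-en-1-yl]oxy}dimethylsilane
Conditions: PPh3, NCS, CH2Cl2, 0 °C → rt
Reagents that add atoms: N-chlorosuccinimide, O=C1CCC(=O)N1Cl
Why: Appel-type chlorination converts the primary homoallylic alcohol into the chloride by SN2 under neutral conditions that spare the silyl ether, and the chloride serves as a robust placeholder for the later C9 iodide.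

Step 4
Reactants: 6 tert-butyl{[(E)-8-chloro-5-methyloct-5-en-1-yl]oxy}dimethylsilane
Product: 7 (E)-8-chloro-5-methyloct-5-enoic acid
Conditions: CrO3, H2SO4, H2O, acetone, 0 °C → rt
Reagents that add atoms: water (from the aqueous Jones reagent), O
Why: In a Jones oxidation the aqueous acid should cleave the primary TBS ether and chromic acid should oxidise the liberated alcohol through the aldehyde hydrate to the acid, the isolated alkene and the alkyl chloride being inert.

Step 5
Reactants: 7 (E)-8-chloro-5-methyloct-5-enoic acid; 8 (R)-4-benzyl-2-oxazolidinone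
Product: 10 (R)-4-benzyl-3-[(E)-8-chloro-5-methyloct-5-enoyl]oxazolidin-2-one, via mixed pivalic anhydride 9 (not isolated)
Conditions: PivCl, Et3N, THF, −20 °C; then LiCl, 8, −20 °C → rt
Reagents that add atoms: none
Why: N-acylation of the oxazolidinone through the mixed pivalic anhydride should occur at the unhindered acyl carbon under the mild LiCl/Et3N protocol, which leaves the alkyl chloride untouched.

Step 6
Reactants: 11 pent-4-yn-1-ol
Product: 12 tert-butyldimethyl(pent-4-yn-1-yloxy)silane
Conditions: TBSCl, imidazole, DMF, rt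
Reagents that add atoms: tert-butyldimethylsilyl chloride, CC(C)(C)[Si](C)(C)Cl
Why: This is the same imidazole-mediated silylation of a primary alcohol as in step 1.

Step 7
Reactants: 12 tert-butyldimethyl(pent-4-yn-1-yloxy)silane
Product: 15 (E)-6-[(tert-butyldimethylsilyl)oxy]-3-methylhex-2-en-1-ol, via alkenylalane 13 (not isolated), via lithium alanate 14 (not isolated)
Conditions: Me3Al, Cp2ZrCl2 (0.25 equiv), CH2Cl2, rt; volatiles removed; n-BuLi, THF, −78 → 0 °C; (CH2O)n, rt
Reagents that add atoms: trimethylaluminium, C[Al](C)C; paraformaldehyde (as formaldehyde), C=O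
Why: Negishi carboalumination followed by hydroxymethylation of the alanate with formaldehyde proceeds with retention at the alkenyl carbon, so the E-C3=C4 allylic alcohol should result.

Step 8
Reactants: 15 (E)-6-[(tert-butyldimethylsilyl)oxy]-3-methylhex-2-en-1-ol
Product: 16 (E)-6-[(tert-butyldimethylsilyl)oxy]-3-methylhex-2-enal
Conditions: MnO2, CH2Cl2, rt
Reagents that add atoms: none
Why: Manganese dioxide oxidation is selective for the allylic alcohol and should stop at the enal without eroding the E geometry.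

Step 9
Reactants: 10 (R)-4-benzyl-3-[(E)-8-chloro-5-methyloct-5-enoyl]oxazolidin-2-one; 16 (E)-6-[(tert-butyldimethylsilyl)oxy]-3-methylhex-2-enal
Product: 18 Evans syn-aldol adduct (1R,2S), via dibutylboron Z-enolate 17 (not isolated)
Conditions: Bu2BOTf, iPr2NEt, CH2Cl2, 0 °C; then 16, −78 → 0 °C; pH 7 buffer, MeOH, H2O2, 0 °C
Reagents that add atoms: none
Why: In the Evans boron aldol the Z-enolate reacts with the enal (1,2-addition) through a Zimmerman–Traxler chair in which the benzyl group of the (R)-auxiliary shields one enolate face, which should set C1 and C2 as the syn pair that later becomes the cis ring fusion.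

Step 10
Reactants: 18 Evans syn-aldol adduct (1R,2S)
Product: 19 β-hydroxy Weinreb amide (1R,2S)
Conditions: MeNHOMe·HCl, Me3Al, CH2Cl2, −20 → 0 °C
Reagents that add atoms: N,O-dimethylhydroxylamine hydrochloride, CNOC.Cl
Why: Aluminium-amide transamidation of an aldol imide with a free β-hydroxyl (Weinreb amide formation) is directed to the exocyclic carbonyl and should release the auxiliary without retro-aldol cleavage or epimerisation at C1.

Step 11
Reactants: 19 β-hydroxy Weinreb amide (1R,2S)
Product: 20 C2-O-TBS Weinreb amide (1R,2S)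
Conditions: TBSOTf, 2,6-lutidine, CH2Cl2, −78 → 0 °C
Reagents that add atoms: tert-butyldimethylsilyl triflate, CC(C)(C)[Si](C)(C)OS(=O)(=O)C(F)(F)F
Why: Silylation with the silyl triflate and a hindered base should protect the hindered secondary allylic alcohol under non-acidic conditions that cannot ionise the allylic C2–O bond.

Step 12
Reactants: 21 tributyl(iodomethyl)stannane; 22 4-methoxybenzyl alcohol
Product: 23 tributyl{[(4-methoxybenzyl)oxy]methyl}stannane
Conditions: NaH, THF/DMF, 0 °C → rt
Reagents that add atoms: none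
Why: Williamson ether synthesis should work well here because the sodium alkoxide displaces iodide from the tin-activated primary carbon.

Step 13
Reactants: 20 C2-O-TBS Weinreb amide (1R,2S); 23 tributyl{[(4-methoxybenzyl)oxy]methyl}stannane
Product: 25 C15 ketone bearing C16-OPMB (1R,2S), via alkoxymethyllithium 24 (not isolated)
Conditions: 23, n-BuLi, THF, −78 °C; then 20, −78 °C; aq. NH4Cl
Reagents that add atoms: none
Why: Tin–lithium exchange gives the α-alkoxymethyllithium (Still hydroxymethyl anion equivalent), which should add once to the Weinreb amide (Weinreb ketone synthesis) at −78 °C without touching the alkyl chloride or epimerising C1.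

Step 14
Reactants: 25 C15 ketone bearing C16-OPMB (1R,2S)
Product: 26 2-(PMB-oxymethyl)vinyl chloride (1S,2S)
Conditions: Tebbe reagent, pyridine (cat.), THF/toluene, −40 → 0 °C
Reagents that add atoms: Tebbe reagent, C[Al-]1(C)C[Ti](C2C=CC=C2)(C2C=CC=C2)[Cl+]1
Why: Tebbe methylenation uses a non-basic titanium methylidene, so the hindered, enolisable ketone should be converted into the C15=C17 methylene without epimerisation at C1 or β-elimination of the C2 silyloxy group.

Step 15
Reactants: 26 2-(PMB-oxymethyl)vinyl chloride (1S,2S)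
Product: 27 C9 iodide (1S,2S)
Conditions: NaI, NaHCO3 (cat.), acetone, reflux
Reagents that add atoms: sodium iodide, [Na+].[I-]
Why: Finkelstein exchange at the primary homoallylic chloride is driven by precipitation of sodium chloride and should leave the ethers and alkenes unchanged.

Step 16
Reactants: 27 C9 iodide (1S,2S); 28 methyl bis(2,2,2-trifluoroethyl)phosphonoacetate
Product: 29 C8 phosphonoacetate with C7-OTBS (1S,2S; C8 epimers)
Conditions: 28 (3 equiv), NaH, DMF, 0 °C → rt; then 27, rt → 45 °C
Reagents that add atoms: none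
Why: C-alkylation of the sodium phosphonoacetate enolate by SN2 at the primary iodide forms C8–C9, an excess of the stabilised anion suppressing double alkylation and the soft nucleophile disfavouring elimination.

Step 17
Reactants: 29 C8 phosphonoacetate with C7-OTBS (1S,2S; C8 epimers)
Product: 30 C7 alcohol (1S,2S; C8 epimers)
Conditions: HF·pyridine, pyridine, THF, 0 °C → rt
Reagents that add atoms: none
Why: Selective desilylation with buffered HF·pyridine should remove the unhindered primary TBS ether much faster than the hindered secondary one at C2, the PMB ether and the phosphonate being inert.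

Step 18
Reactants: 30 C7 alcohol (1S,2S; C8 epimers)
Product: 31 seco aldehyde phosphonate (1S,2S; C8 epimers)
Conditions: Dess–Martin periodinane, NaHCO3, CH2Cl2, 0 °C → rt
Reagents that add atoms: none
Why: Dess–Martin oxidation under buffered, near-neutral conditions should give the C7 aldehyde without over-oxidation and without engaging the acidic C8–H.

Step 19
Reactants: 31 seco aldehyde phosphonate (1S,2S; C8 epimers)
Product: 34 macrocyclic C19 methyl ester (1S,2S), via potassium phosphonate carbanion 32 (not isolated), via β-oxido phosphonate 33 (not isolated)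
Conditions: 18-crown-6 (5 equiv), THF (1 mM in 31), −78 °C; KHMDS (1.05 equiv) added slowly; −78 → −20 °C
Reagents that add atoms: none
Why: KHMDS deprotonates C8 to the crown-separated potassium carbanion 32, which adds to the C7 aldehyde of the same chain to give the β-oxido phosphonate 33; with the electron-poor trifluoroethyl ester groups this adduct closes onto phosphorus and expels potassium bis(trifluoroethyl) phosphate faster than it reverts, so the kinetic adduct is translated into the enoate with C6 cis to C19. The closest known reaction type is the Still–Gennari olefination with α-alkyl phosphonoacetates run as an intramolecular Horner–Wadsworth–Emmons macrocyclisation. The 14-membered carbocycle is closed end-to-end by formation of C7=C8 from the ω-formyl phosphonate under high dilution, the chain being stiffened by the two E-alkenes and the 1,1-disubstituted alkene. No stereocentre is created: C1 and C2 lie far from the reacting termini, and the C8 epimers of 31 converge. The step needs the Z-enoate geometry and cyclisation over oligomerisation; the first rests on the trifluoroethyl phosphonate with a dissociated potassium counter-ion at low temperature, the second on the 1 mM concentration, and because this geometry places C6 and C9 trans across the new alkene the ring should accommodate it. The aldehyde is the only electrophile and C8–H the only acidic site, since the C2 and C16 oxygens are masked as ethers.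

Step 20
Reactants: 34 macrocyclic C19 methyl ester (1S,2S)
Product: 35 macrocyclic C19 allylic alcohol (1S,2S)
Conditions: DIBAL-H (2.5 equiv), CH2Cl2, −78 °C; Rochelle salt
Reagents that add atoms: none
Why: DIBAL 1,2-reduction of the enoate, the only carbonyl group present, should give the allylic alcohol with the C7=C8 geometry retained.

Step 21
Reactants: 35 macrocyclic C19 allylic alcohol (1S,2S)
Product: 36 macrocyclic C19 acetate (1S,2S)
Conditions: Ac2O, pyridine, DMAP (cat.), CH2Cl2, 0 °C → rt
Reagents that add atoms: acetic anhydride, CC(=O)OC(C)=O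
Why: DMAP-catalysed acetylation of the only free hydroxyl installs the C19 acetate.

Step 22
Reactants: 36 macrocyclic C19 acetate (1S,2S)
Product: 37 C16 alcohol with C2-OTBS (1S,2S)
Conditions: DDQ, CH2Cl2/pH 7 buffer, 0 °C
Reagents that add atoms: none
Why: Oxidative PMB cleavage with DDQ proceeds by hydride abstraction from the electron-rich benzyl ether and hydrolysis, and should leave the silyl ether, the acetate and the isolated alkenes untouched.

Step 23
Reactants: 37 C16 alcohol with C2-OTBS (1S,2S)
Product: 38 2-methylene-1,4-diol (1S,2S)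
Conditions: TBAF, AcOH, THF, rt
Reagents that add atoms: none
Why: Fluoride-mediated desilylation buffered with acetic acid should free the C2 hydroxyl without cleaving or migrating the remote allylic acetate.

Step 24
Reactants: 38 2-methylene-1,4-diol (1S,2S)
Product: 41 target lactone CNP0158848.2, via hydroxy enal 39 (not isolated), via lactol 40 (not isolated)
Conditions: TEMPO (0.2 equiv), PhI(OAc)2 (2.5 equiv), CH2Cl2, rt
Reagents that add atoms: none
Why: In the TEMPO/PhI(OAc)2 oxidative lactonisation the oxoammonium salt oxidises the primary allylic alcohol in preference to the secondary one, the enal closes onto the C2 hydroxyl as a five-membered lactol, and this is oxidised to the α-methylene lactone with C1 and C2 untouched.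

**Compound list**

1 | hex-5-yn-1-ol | C#CCCCCO | starting material
2 | tert-butyl(hex-5-yn-1-yloxy)dimethylsilane | C#CCCCCO[Si](C)(C)C(C)(C)C | intermediate
3 | [(1E)-6-(tert-butyldimethylsilyloxy)-2-methylhex-1-en-1-yl]dimethylalane (alkenylalane) | C[Al](C)/C=C(\C)CCCCO[Si](C)(C)C(C)(C)C | intermediate
4 | lithium butyl[(1E)-6-(tert-butyldimethylsilyloxy)-2-methylhex-1-en-1-yl]dimethylalanate (lithium alanate) | [Li+].CCCC[Al-](C)(C)/C=C(\C)CCCCO[Si](C)(C)C(C)(C)C | intermediate
5 | (E)-8-[(tert-butyldimethylsilyl)oxy]-4-methyloct-3-en-1-ol | OCC/C=C(\C)CCCCO[Si](C)(C)C(C)(C)C | intermediate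
6 | tert-butyl{[(E)-8-chloro-5-methyloct-5-en-1-yl]oxy}dimethylsilane | ClCC/C=C(\C)CCCCO[Si](C)(C)C(C)(C)C | intermediate
7 | (E)-8-chloro-5-methyloct-5-enoic acid (C9–C15 acid) | ClCC/C=C(\C)CCCC(=O)O | intermediate
8 | (R)-4-benzyl-2-oxazolidinone | O=C1N[C@H](Cc2ccccc2)CO1 | starting material
9 | mixed pivalic anhydride of acid 7 | ClCC/C=C(\C)CCCC(=O)OC(=O)C(C)(C)C | intermediate
10 | (R)-4-benzyl-3-[(E)-8-chloro-5-methyloct-5-enoyl]oxazolidin-2-one | ClCC/C=C(\C)CCCC(=O)N1[C@H](Cc2ccccc2)COC1=O | intermediate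
11 | pent-4-yn-1-ol | C#CCCCO | starting material
12 | tert-butyldimethyl(pent-4-yn-1-yloxy)silane | C#CCCCO[Si](C)(C)C(C)(C)C | intermediate
13 | [(1E)-5-(tert-butyldimethylsilyloxy)-2-methylpent-1-en-1-yl]dimethylalane (alkenylalane) | C[Al](C)/C=C(\C)CCCO[Si](C)(C)C(C)(C)C | intermediate
14 | lithium butyl[(1E)-5-(tert-butyldimethylsilyloxy)-2-methylpent-1-en-1-yl]dimethylalanate (lithium alanate) | [Li+].CCCC[Al-](C)(C)/C=C(\C)CCCO[Si](C)(C)C(C)(C)C | intermediate
15 | (E)-6-[(tert-butyldimethylsilyl)oxy]-3-methylhex-2-en-1-ol | OC/C=C(\C)CCCO[Si](C)(C)C(C)(C)C | intermediate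
16 | (E)-6-[(tert-butyldimethylsilyl)oxy]-3-methylhex-2-enal (C2–C7 enal) | O=C/C=C(\C)CCCO[Si](C)(C)C(C)(C)C | intermediate
17 | dibutylboron Z-enolate of imide 10 | CCCC[B](CCCC)O/C(=C\CC/C(C)=C/CCCl)N1[C@H](Cc2ccccc2)COC1=O | intermediate
18 | Evans syn-aldol adduct: (R)-4-benzyl-3-[(2R,3S,4E)-8-(tert-butyldimethylsilyloxy)-2-[(E)-6-chloro-3-methylhex-3-en-1-yl]-3-hydroxy-5-methyloct-4-enoyl]oxazolidin-2-one (cembrane 1R,2S) | CC(C)(C)[Si](C)(C)OCCC/C(C)=C/[C@H](O)[C@H](C(=O)N1[C@H](Cc2ccccc2)COC1=O)CC/C(C)=C/CCCl | intermediate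
19 | β-hydroxy Weinreb amide: (2R,3S,4E)-8-(tert-butyldimethylsilyloxy)-2-[(E)-6-chloro-3-methylhex-3-en-1-yl]-3-hydroxy-N-methoxy-N,5-dimethyloct-4-enamide | CC(C)(C)[Si](C)(C)OCCC/C(C)=C/[C@H](O)[C@H](C(=O)N(C)OC)CC/C(C)=C/CCCl | intermediate
20 | C2-O-TBS Weinreb amide (cembrane 1R,2S; TBS ethers at C2 and C7 oxygens, chloride at C9) | CC(C)(C)[Si](C)(C)OCCC/C(C)=C/[C@H](O[Si](C)(C)C(C)(C)C)[C@H](C(=O)N(C)OC)CC/C(C)=C/CCCl | intermediate
21 | tributyl(iodomethyl)stannane | CCCC[Sn](CCCC)(CCCC)CI | starting material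
22 | 4-methoxybenzyl alcohol | COc1ccc(CO)cc1 | starting material
23 | tributyl{[(4-methoxybenzyl)oxy]methyl}stannane | CCCC[Sn](CCCC)(CCCC)COCc1ccc(OC)cc1 | intermediate
24 | [(4-methoxybenzyl)oxy]methyllithium (alkoxymethyllithium) | [Li]COCc1ccc(OC)cc1 | intermediate
25 | C15 ketone bearing C16-OPMB (cembrane 1R,2S) | CC(C)(C)[Si](C)(C)OCCC/C(C)=C/[C@H](O[Si](C)(C)C(C)(C)C)[C@H](C(=O)COCc1ccc(OC)cc1)CC/C(C)=C/CCCl | intermediate
26 | 2-(PMB-oxymethyl)vinyl chloride: C15=C17 methylene, C16-OPMB, C2-OTBS, C7-OTBS, C9-Cl (1S,2S) | CC(C)(C)[Si](C)(C)OCCC/C(C)=C/[C@H](O[Si](C)(C)C(C)(C)C)[C@H](C(=C)COCc1ccc(OC)cc1)CC/C(C)=C/CCCl | intermediate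
27 | C9 iodide (1S,2S) | CC(C)(C)[Si](C)(C)OCCC/C(C)=C/[C@H](O[Si](C)(C)C(C)(C)C)[C@H](C(=C)COCc1ccc(OC)cc1)CC/C(C)=C/CCI | intermediate
28 | methyl bis(2,2,2-trifluoroethyl)phosphonoacetate | COC(=O)CP(=O)(OCC(F)(F)F)OCC(F)(F)F | starting material
29 | C8 phosphonoacetate with C7-OTBS (1S,2S; C8 epimers) | CC(C)(C)[Si](C)(C)OCCC/C(C)=C/[C@H](O[Si](C)(C)C(C)(C)C)[C@H](C(=C)COCc1ccc(OC)cc1)CC/C(C)=C/CCC(C(=O)OC)P(=O)(OCC(F)(F)F)OCC(F)(F)F | intermediate
30 | C7 alcohol (1S,2S; C8 epimers) | OCCC/C(C)=C/[C@H](O[Si](C)(C)C(C)(C)C)[C@H](C(=C)COCc1ccc(OC)cc1)CC/C(C)=C/CCC(C(=O)OC)P(=O)(OCC(F)(F)F)OCC(F)(F)F | intermediate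
31 | seco aldehyde phosphonate: C7 aldehyde, C8 bis(trifluoroethyl)phosphonate and methyl ester, C2-OTBS, C16-OPMB (1S,2S; C8 epimers) | O=CCC/C(C)=C/[C@H](O[Si](C)(C)C(C)(C)C)[C@H](C(=C)COCc1ccc(OC)cc1)CC/C(C)=C/CCC(C(=O)OC)P(=O)(OCC(F)(F)F)OCC(F)(F)F | intermediate
32 | potassium phosphonate carbanion of 31 | [K+].O=CCC/C(C)=C/[C@H](O[Si](C)(C)C(C)(C)C)[C@H](C(=C)COCc1ccc(OC)cc1)CC/C(C)=C/CC[C-](C(=O)OC)P(=O)(OCC(F)(F)F)OCC(F)(F)F | intermediate
33 | macrocyclic potassium β-oxido phosphonate (C7/C8 configuration not fixed) | [K+].C=C(COCc1ccc(OC)cc1)[C@@H]1CC/C(C)=C/CCC(C(=O)OC)(P(=O)(OCC(F)(F)F)OCC(F)(F)F)C([O-])CC/C(C)=C/[C@@H]1O[Si](C)(C)C(C)(C)C | intermediate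
34 | macrocyclic C19 methyl ester: 14-membered triene, C6 cis to CO2Me across C7=C8, C2-OTBS, C16-OPMB (1S,2S) | C=C(COCc1ccc(OC)cc1)[C@@H]1CC/C(C)=C/CC/C(C(=O)OC)=C/CC/C(C)=C/[C@@H]1O[Si](C)(C)C(C)(C)C | intermediate
35 | macrocyclic C19 allylic alcohol (1S,2S) | C=C(COCc1ccc(OC)cc1)[C@@H]1CC/C(C)=C/CC/C(CO)=C/CC/C(C)=C/[C@@H]1O[Si](C)(C)C(C)(C)C | intermediate
36 | macrocyclic C19 acetate (1S,2S) | C=C(COCc1ccc(OC)cc1)[C@@H]1CC/C(C)=C/CC/C(COC(C)=O)=C/CC/C(C)=C/[C@@H]1O[Si](C)(C)C(C)(C)C | intermediate
37 | C16 alcohol with C2-OTBS (1S,2S) | C=C(CO)[C@@H]1CC/C(C)=C/CC/C(COC(C)=O)=C/CC/C(C)=C/[C@@H]1O[Si](C)(C)C(C)(C)C | intermediate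
38 | 2-methylene-1,4-diol (C16-OH, C2-OH; 1S,2S) | C=C(CO)[C@@H]1CC/C(C)=C/CC/C(COC(C)=O)=C/CC/C(C)=C/[C@@H]1O | intermediate
39 | hydroxy enal (C16 aldehyde, C2-OH) | C=C(C=O)[C@@H]1CC/C(C)=C/CC/C(COC(C)=O)=C/CC/C(C)=C/[C@@H]1O | intermediate
40 | lactol (C16 hemiacetal, configuration at C16 not fixed) | C=C1C(O)O[C@H]2/C=C(\C)CC/C=C(\COC(C)=O)CC/C=C(\C)CC[C@@H]12 | intermediate
41 | CNP0158848.2, cis-fused α-methylene-γ-lactone (1S,2S) | C=C1C(=O)O[C@H]2/C=C(\C)CC/C=C(\COC(C)=O)CC/C=C(\C)CC[C@@H]12 | target

**Summary**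

Total step count: 24.
Longest linear sequence: 20 steps (steps 1–5, 9–11, 13–24, from hex-5-yn-1-ol 1 to 41).

**Steps most likely to fail**

1. Step 19. Intermolecular olefination may outrun ring closure and give oligomers, and the adduct may equilibrate before elimination so that the geometry at C7=C8 erodes. The fallback changes the activating group on phosphorus to a diaryl phosphonate, which is Z-selective with a sodium counter-ion. It sets out from iodide 27, which alkylates the sodium salt of ethyl bis(2-methylphenyl)phosphonoacetate (NaH, DMSO/THF) to give the diaryl phosphonate with C7-OTBS F1. HF·pyridine then frees the C7 alcohol F2, and Dess–Martin oxidation gives the aldehyde diaryl phosphonate F3. Ring closure under Ando conditions (NaH, THF, −78 → 0 °C, 1 mM) should give the macrocyclic C19 ethyl ester F4. DIBAL reduction of F4 returns to the route at alcohol 35.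

2. Step 16. Displacement at the homoallylic iodide may be slow, so that the fluorinated phosphonate anion decomposes by ester exchange at phosphorus or the product is alkylated a second time on warming. The fallback replaces the halide displacement by a low-temperature alkylation with a far better leaving group. It sets out from iodide 27, which is displaced with caesium acetate (DMF, 50 °C) to the C9 acetate F5. Methanolysis (K2CO3, MeOH) gives the C9 alcohol F6, and Tf2O/2,6-lutidine at −78 °C gives the C9 triflate F7. F7 is added at once to the sodium enolate of 28 in THF at −78 → 0 °C, which returns to the route at phosphonate 29.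

3. Step 13. Tin–lithium exchange may be incomplete, the α-alkoxy carbanion may rearrange before it adds, or it may enolise the hindered amide with loss of the C2 silyloxy group. The fallback builds the 2-(alkoxymethyl)vinyl unit by cross-coupling instead of carbonyl addition and methylenation. It sets out from Weinreb amide 20, which MeMgBr (THF, 0 °C) converts into the C15 methyl ketone F8. Kinetic enolisation on the methyl side (KHMDS, PhNTf2, THF, −78 °C) gives the enol triflate F9. Stille coupling of F9 with stannane 23 (Pd(PPh3)4, LiCl, dioxane, 80 °C) returns to the route at alkene 26, so that step 14 is bypassed as well.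

**Further compounds**

F1 | step 19 | ethyl bis(2-methylphenyl)phosphonoacetate alkylated at C8, C7-OTBS (1S,2S; C8 epimers) | CC(C)(C)[Si](C)(C)OCCC/C(C)=C/[C@H](O[Si](C)(C)C(C)(C)C)[C@H](C(=C)COCc1ccc(OC)cc1)CC/C(C)=C/CCC(C(=O)OCC)P(=O)(Oc1ccccc1C)Oc1ccccc1C
F2 | step 19 | C7 alcohol of the diaryl phosphonate | OCCC/C(C)=C/[C@H](O[Si](C)(C)C(C)(C)C)[C@H](C(=C)COCc1ccc(OC)cc1)CC/C(C)=C/CCC(C(=O)OCC)P(=O)(Oc1ccccc1C)Oc1ccccc1C
F3 | step 19 | C7 aldehyde of the diaryl phosphonate | O=CCC/C(C)=C/[C@H](O[Si](C)(C)C(C)(C)C)[C@H](C(=C)COCc1ccc(OC)cc1)CC/C(C)=C/CCC(C(=O)OCC)P(=O)(Oc1ccccc1C)Oc1ccccc1C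
F4 | step 19 | macrocyclic C19 ethyl ester (1S,2S) | C=C(COCc1ccc(OC)cc1)[C@@H]1CC/C(C)=C/CC/C(C(=O)OCC)=C/CC/C(C)=C/[C@@H]1O[Si](C)(C)C(C)(C)C
F5 | step 16 | C9 acetate (1S,2S) | CC(C)(C)[Si](C)(C)OCCC/C(C)=C/[C@H](O[Si](C)(C)C(C)(C)C)[C@H](C(=C)COCc1ccc(OC)cc1)CC/C(C)=C/CCOC(C)=O
F6 | step 16 | C9 alcohol (1S,2S) | CC(C)(C)[Si](C)(C)OCCC/C(C)=C/[C@H](O[Si](C)(C)C(C)(C)C)[C@H](C(=C)COCc1ccc(OC)cc1)CC/C(C)=C/CCO
F7 | step 16 | C9 triflate (1S,2S) | CC(C)(C)[Si](C)(C)OCCC/C(C)=C/[C@H](O[Si](C)(C)C(C)(C)C)[C@H](C(=C)COCc1ccc(OC)cc1)CC/C(C)=C/CCOS(=O)(=O)C(F)(F)F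
F8 | step 13 | C15 methyl ketone (1R,2S) | CC(C)(C)[Si](C)(C)OCCC/C(C)=C/[C@H](O[Si](C)(C)C(C)(C)C)[C@H](C(C)=O)CC/C(C)=C/CCCl
F9 | step 13 | C15 enol triflate (1R,2S) | CC(C)(C)[Si](C)(C)OCCC/C(C)=C/[C@H](O[Si](C)(C)C(C)(C)C)[C@H](C(=C)OS(=O)(=O)C(F)(F)F)CC/C(C)=C/CCCl
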